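Free monomer cannot enter chains without initiator, and initiator also turns chain units into isomer of the product.

| setting | grey | teal | green | red |
|---|---|---|---|---|
| free monomer | 0.076 M | 0.076 M | 0.076 M (fed, over 1.00 d) | 0.076 M |
| initiator | 0.38 mM | 0.38 mM | 0.38 mM | 0.38 mM |
| time | 2.0 d |  | 2.0 d |  |
| remark | everything together in a closed stirred flask, run for 2.0 d | a single well-mixed tank run continuously and read at steady state, 2.0 d in it on average | all but free monomer at the start; free monomer goes in evenly over 1.00 d, the run ends at 2.0 d | one stirred flow tank at steady state, fed with the mixture as stated, mean residence time 20.0 d |

* the set-up with the highest amount of monomer in chains at the outlet or at the end, in percent of the free monomer put in ("none" if the first two lie within 2 percentage points) (grey / teal / green / red / none)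
* amount of monomer in chains at the outlet or at the end, in percent of the free monomer put in, grey
* amount of monomer in chains at the outlet or at the end, in percent of the free monomer put in, teal
* amount of monomer in chains at the outlet or at the end, in percent of the free monomer put in, green
* amount of monomer in chains at the outlet or at the end, in percent of the free monomer put in, red

- the stated concentrations are those of everything mixed, before any reaction; amounts are the same in each set-up
- the feed brings no volume worth counting
- run time (grey): 2.0 d

    monomer in chains + initiator ⇌ isomer of the product + initiator, rate k1*[initiator]*[monomer in chains] forward; the back reaction follows from the equilibrium constant (K1 = 4.47, k1 = 198 L mol⁻¹ h⁻¹)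
    free monomer + initiator → living end + monomer in chains (k2 = 1.05 L mol⁻¹ h⁻¹)
    free monomer + living end → monomer in chains + living end, rate k3*[living end]*[free monomer] (k3 = 879 L mol⁻¹ h⁻¹)

I write free monomer, monomer in chains and isomer of the product as fractions of the free monomer charge, and initiator as a share of its own charge. In words, initiator slowly starts living ends, living ends quickly add free monomer to chains, and initiator reversibly isomerises chain units.

Which numbers must be known well? K1 sets a floor: at equilibrium a fraction 18.3% of the chain material remains monomer in chains, and K1 matters mostly late. The constants k2 and k3 set the start-up. Step 2 by itself, with initiator held at its charge, is slow, with a half-life of 72 d. Early on, while free monomer and initiator stand near their charges, living ends grow in step with time, so free monomer falls at first as an exponential of time squared; this is an early law and does not hold to the end of the run. Stretching it to the half-way point gives a rough half-way time of 0.300 d, which is short against the run, and both constants sit under a square root. Errors there matter little.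

The numbers that matter are k1 and the initiator present. Each living end costs one initiator. Dividing step 2 by step 3 and integrating over the whole charge of free monomer says that the logarithm of one over the share of initiator left equals the share spent plus 0.239. Trying an even split for the share spent gives a share left of 0.478, about half of the charge, and I use that share throughout.

My carried quantity is the isomer clock, 1.06 d⁻¹: k1 times the initiator present, enlarged by the way back. The excess of chain share over the floor decays exponentially at this rate. In grey the exponent is 1.79, so an error in k1 reaches the excess multiplied by that figure.

Chains in grey are aged by the run less the half-way time, giving 31.9%. Averaging the exponential over the feed gives green 42.4%. In a tank, spread ages turn the exponential into one over one plus clock times stay, so red comes to 22.0%. For teal, with some free monomer unreacted, I commit to a ceiling of 39.8%. My choice is green.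

The forecast also names green, with 34.6% for grey, 33.8% for teal, 44% for green and 20.8% for red, holding that “the yield is set by how long the chains sit with initiator”. Its numbers differ from mine, but the choice is the same.

The simulation gives green: grey 34.2%, teal 33.8%, green 44.3%, red 20.8%.

The main reason for the green figure is isomerisation: the same run without step 1 holds 99.5% in chains instead of 44.3%. The same flask as grey with 1.5 × 10⁻⁴ M of initiator ends with 26.6% of that charge, so my clock of 1.06 d⁻¹ shrinks in proportion to the initiator present, to 0.232 d⁻¹. With its half-way time scaled to 0.478 d, the clock gives 75.7%, and that flask holds 73.7% in chains.

(The rate constants come from no measurement; the run is a simulation.)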